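Count turnovers: in a flask where the double product passes to tetra adduct with reagent in excess, a pseudo-first-order step, I follow how many e-foldings it has had by 20 min.

in all of them: substrate 0.10 M
- alder: reagent 0.16 M; run made earlier
- ash: reagent 0.46 M; run made earlier
- gamma: reagent 0.120 M; time 20 min
- beta: reagent 0.200 M; time 20 min
- eta: reagent 0.400 M; time 20 min

- alder (time / min: tetra adduct / %, double product / %): 4.00: 1.1, 24.4; 8.00: 2.2, 27.3; 12.0: 3.1, 26.2; 15.0: 4.2, 25.5; 20.0: 5.3, 23.6
- ash (time / min: tetra adduct / %, double product / %): 1.50: 3.3, 48.8; 3.00: 14.1, 49.0; 6.00: 32.6, 34.8; 10.0: 47.8, 21.6; 20.0: 63.5, 7.0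

(readings scatter by 0.5 percentage points)

1. final tetra adduct, as a percentage of the substrate charged, for each flask in turn (gamma, beta, eta)



I call the pool P the sum of double product and tetra adduct, and the turnover count N = ln(P / double product). At 20.0 min, alder has P = 28.9 % and N = 0.203, while ash has P = 70.5 % and N = 2.31; these are readings and carry their scatter. The slope between the two runs, the turnovers counted at that time per molar of reagent charged, with substrate charged the same, is 7.02 L mol⁻¹, and the line through these two readings reaches zero at c(reagent) = 0.131 M.

Two extreme flasks can be solved in the head. In the frozen one, N is far below one and tetra adduct stays near zero; in the finished one, N is far above one and tetra adduct equals P. Drawing P on a straight line between the runs as well gives 34.4 % for beta and 62.2 % for eta. But beta has N = 0.484 and eta has N = 1.89, so both lie between the extremes, at P(1 − e^−N): I reckon 13.2 % for beta and 52.8 % for eta. Gamma's charge of 0.120 M stands below the zero of the line, so I give gamma no figure from the line and set its tetra adduct under alder's reading of 5.3 %.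

The forecast, whose ground is that “a rapid stage splits substrate between double product and an unseen loss route”, gives 0.7 % for gamma, 13 % for beta and 53 % for eta. The flasks give 1.23 % of tetra adduct in gamma, 12.4 % in beta and 54.9 % in eta.

    substrate + reagent → single product (k = 0.0935 L mol⁻¹ s⁻¹)
    reagent + single product → double product (k = 0.0624 L mol⁻¹ s⁻¹)
    reagent + double product → triple product (k = 0.00999 L mol⁻¹ s⁻¹)
    reagent + triple product → tetra adduct (k = 0.0671 L mol⁻¹ s⁻¹)
    single product → side product (k = 0.00791 s⁻¹)

Gamma ends with 3.8 % of its own reagent charge still unbound. The same slope also gives a figure for the double product at 20.0 min: for beta, P e^−N gives 21.2 % against the 26.1 % that stands there, and for eta it gives 9.41 % against 11.5 %.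

The readings come from a simulation with made-up constants; noise was put on by code.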